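## Structural features

The target is a 2,4-disubstituted furan whose C2 is bonded to C2 of a 1,4-benzoquinone ring and whose C4 carries a secondary carbinol carbon. This carbon is the only stereocentre (S; O > furan carbon > CH2 > H). It continues as a prenyl-terminated chain (4-methylpent-3-enyl in all), and its oxygen is acylated by 3-methylbut-2-enoic acid. With no neighbouring stereocentre, the stereochemical problem is purely one of absolute configuration. The fragile groups are the quinone (electrophilic, oxidising, intolerant of bases and organometallic reagents), the electron-rich furan (acids and oxidants), the furylic ester (ionisation), the β,β-dimethylacrylate (loss of conjugation) and the trisubstituted alkene. The real difficulty is an enantiopure furyl carbinol with a linear prenyl arm: a prenyl metal reagent adding to a furan aldehyde would give the branched α,α-dimethylallyl isomer, and routes through a furan-stabilised cation risk racemisation. The key step exploits the bond between furan C4 and the carbinol carbon: the carbinol carbon becomes a configurationally defined nucleophile, the furan a boronic ester, and boron is turned into the oxygen afterwards. The quinone is carried as a 2,5-dimethoxyphenyl ring, attached late to the remaining free α-position of the furan (C2 of the target) and oxidised last.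

## Logic of the disconnections

14 to 13. The two quinone carbonyl groups are traced back to two aryl methyl ethers. A quinone would not survive organolithium, boron-ate or palladium/base chemistry, so it is masked until the end, and the gain is a robust arene. The forward step needs an oxidant that takes the dimethoxyarene faster than the furan and leaves the ester and the alkene alone.

13 to 10 + 11. The bond between furan C2 and the arene is cut. It is the only bond between two sp2 fragments, and both halves become simple: 11 is purchased and 10 is a 3-substituted furan with two free α-positions. The forward step must functionalise only the α-C–H remote from the side chain (sterically controlled borylation to 12) and must couple 12 before it loses boron.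

10 to 8 + 9. The acyl C–O bond of the ester is cut. The acid part is commercial and the stereocentre is untouched, since the carbinol C–O bond is never broken. The acylation must keep the acyl double bond in conjugation and must not ionise the furylic alcohol.

8 to 7. The carbinol C–O bond is exchanged for a C–B bond. A boronic ester at this carbon is exactly what the stereospecific homologation delivers, and its oxidation is retentive. The oxidant must spare the furan and the alkene.

7 to 3 + 4. The bond between the carbinol carbon and the furan carbon (C3 of 4, C4 of the target) is cut, with the carbinol carbon as the nucleophile 5 and boron as the acceptor in 6. This removes the stereocentre and the only skeletal bond that is hard to make, and it leaves an achiral carbamate and a purchased boronic ester. The forward step demands an enantioselective α-deprotonation, a stereoretentive borylation and a clean 1,2-shift of the furyl group.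

3 to 1 + 2. The carbamate C–O bond is cut to two commercial materials. The only demand is a complete acylation of a primary alcohol.

## Other disconnections considered

Alternative 1: The cut goes through the furan ring. Furan C2–C3 and O1–C2 are opened and the C4 substituent is traded for iodine, which leads back to 2,5-dimethoxybenzoyl chloride (A1) and the tetrahydropyranyl ether of prop-2-yn-1-ol (A2).
- Forward key step: A1 and A2 would be coupled with PdCl2(PPh3)2/CuI and Et3N to the alkynyl ketone A3. NaI and p-toluenesulfonic acid would then add HI across the triple bond (iodide at the β-carbon), free the hydroxyl group from its acetal and let it condense with the ketone. This would give 2-(2,5-dimethoxyphenyl)-4-iodofuran (A4) in one flask.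
- In its favour: the 2,4-pattern is fixed by ring construction and not by a steric preference in a C–H functionalisation. The aryl–furan bond exists from the first step, so no labile 2-furylboron species is needed, and the reagents are cheap. On regiochemical certainty of the furan this plan is better than the chosen one.
- Against it here: the step creates no stereocentre, and A4 still lacks the whole chiral side chain. The iodide would have to become a boronic ester and go through the same homologation with 3. Otherwise it would be metallated and added to an aldehyde, giving a racemate that needs oxidation and asymmetric reduction. The central problem is postponed, not solved.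
- Comparison: in mechanism, a polar addition and cyclocondensation builds an achiral heteroarene, whereas the chosen 1,2-metallate shift builds the stereocentre. In step count it needs about seven steps to 14 against six. It shares the final oxidative demethylation, so on the end game the two are equal.

Alternative 2: The cut is made in the six-membered carbocycle, which shrinks to a 4-hydroxy-4-vinylcyclobutenone, (S)-1-[5-(4-ethenyl-4-hydroxy-3-oxocyclobut-1-en-1-yl)furan-3-yl]-4-methylpent-3-en-1-yl 3-methylbut-2-enoate (A5).
- Forward key step: heating A5 in toluene would open the four-membered ring in a four-electron electrocyclic reaction to a dienylketene. The ketene carbon would bond to the terminal vinyl carbon in a six-electron electrocyclisation, and tautomerisation would give the hydroquinone (S)-1-[5-(2,5-dihydroxyphenyl)furan-3-yl]-4-methylpent-3-en-1-yl 3-methylbut-2-enoate (A6). A mild oxidant would then give 14.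
- In its favour: the ring forms without any reagent, under neutral conditions, with unambiguous placement of the furyl group. It arrives at the hydroquinone level, from which the quinone needs only Ag2O or air. This is better than the chosen plan, which must expose a furan to (NH4)2Ce(NO3)6.
- Against it here: A5 must already hold the furan, the stereocentre and the ester, so the stereochemical problem would still be solved by the chemistry of steps 1 to 4. The four-membered ring would have to be attached at the furan α-position from a cyclobutenedione without stabilising alkoxy groups, because the quinone of 14 has three unsubstituted positions. A vinyl metal reagent would have to choose one of two ring carbonyl groups in the presence of an ester. A5 itself is sensitive to acid and base.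
- Comparison: the pericyclic cascade is mechanistically as well founded as the metallate shift, but it addresses the ring that is easiest to buy. In step economy it is clearly longer than six steps.

Alternative 3: The cut is the ester C–O bond at the stereocentre, combined with a cyclopropane drawn between the carbinol carbon and the alkene carbon. This leads to the acid 9 and 2-[(1S,2S)-2-[5-(2,5-dimethoxyphenyl)furan-3-yl]cyclopropyl]propan-2-ol (A7). The 1S,2S trans isomer is the one that inversion at the furyl-bearing carbon would convert into the S ester.
- Forward key step: acid would ionise the tertiary alcohol of A7 to a cyclopropylcarbinyl cation. 9 would attack the furyl-bearing ring carbon opposite to the breaking ring bond, and the ring would open to the trisubstituted alkene. The product A8, (S)-1-[5-(2,5-dimethoxyphenyl)furan-3-yl]-4-methylpent-3-en-1-yl 3-methylbut-2-enoate, is the same compound as 13.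
- In its favour: one step forms the ester bond, the stereocentre and the prenyl alkene, which the chosen plan spreads over three steps. On bond economy at the stereocentre it is better. The chirality of A7 could come from a catalytic asymmetric cyclopropanation, so the chiral source is catalytic and not a stoichiometric diamine, which is also better. No cryogenic organolithium is needed.
- Against it here: the stereochemical outcome depends on the acid arriving before the cation relaxes to an open, furan-stabilised cation. The furyl group stabilises positive charge at exactly the carbon that must invert cleanly, so partial racemisation is a real danger. A carboxylic acid is a weak nucleophile. The Brønsted acid meets an electron-rich arylfuran, and the product is itself a furylic ester that can ionise again. Ring expansion, elimination and capture at the tertiary carbon compete.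
- Comparison: the chosen plan is stronger on stereochemical fidelity, because every stereochemical event is concerted and stereospecific. In step count, A7 needs the arylfuran core, an alkene, the cyclopropanation and a double methyl addition before the key step, so the total is not shorter.

Key step: step 2

Assumption: (+)-sparteine is taken as a purchasable reagent (the (+)-sparteine surrogate would be expected to act in the same sense), and the descriptor S of the target follows from the priorities O > furan carbon > CH2 > H.

## Route

Step 1
Reactants: 1 4-methylpent-3-en-1-ol; 2 N,N-diisopropylcarbamoyl chloride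
Product: 3 4-methylpent-3-en-1-yl N,N-diisopropylcarbamate
Conditions: Et3N, CH2Cl2, reflux, 24 h
Reagents that add atoms: none
Why: Carbamate formation by O-acylation of a primary alcohol with a carbamoyl chloride; the alkene is a bystander and no stereocentre is involved.

Step 2
Reactants: 3 4-methylpent-3-en-1-yl N,N-diisopropylcarbamate; 4 2-(furan-3-yl)-4,4,5,5-tetramethyl-1,3,2-dioxaborolane
Product: 7 (S)-2-[1-(furan-3-yl)-4-methylpent-3-en-1-yl]-4,4,5,5-tetramethyl-1,3,2-dioxaborolane, via lithiated carbamate 5 (not isolated), via boronate complex 6 (not isolated)
Conditions: s-BuLi, (+)-sparteine, Et2O, −78 °C, 5 h; then 4, −78 °C, 1 h; then MgBr2·OEt2, −78 °C to reflux, 16 h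
Reagents that add atoms: none
Why: The carbamate carbonyl binds s-BuLi·(+)-sparteine and the chiral base removes the pro-R proton of the O–CH2 group, giving the dipole-stabilised and at −78 °C configurationally stable R organolithium 5, an umpoled carbinol carbon. 5 adds to the boron of 4 with retention to give the ate complex 6, and on warming with MgBr2·OEt2 the furan-3-yl group shifts from boron to carbon antiperiplanar to the leaving carbamate, which inverts that carbon and forms the bond to the furan carbon that is C4 of the target. The closest known reaction type is the sparteine-mediated lithiation of primary alkyl carbamates followed by borylation with aryl pinacol boronic esters and Matteson-type 1,2-metallate rearrangement. No ring is closed. The one new stereocentre is controlled by the chiral diamine in the deprotonation and is passed on stereospecifically: retention then inversion turns R-configured 5 into S-configured 7, whose boron occupies the place that oxygen takes in the target. The step needs α-deprotonation in preference to removal of the allylic protons, which precomplexation to the carbamate and the low temperature secure, and it needs migration of the furyl group in preference to a pinacol oxygen, which the high migratory aptitude of the electron-rich heteroaryl group and the Lewis acid secure. The trisubstituted alkene is inert to the organolithium and, because the linear chain is already in place, no branched prenyl isomer can form.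

Step 3
Reactants: 7 (S)-2-[1-(furan-3-yl)-4-methylpent-3-en-1-yl]-4,4,5,5-tetramethyl-1,3,2-dioxaborolane
Product: 8 (S)-1-(furan-3-yl)-4-methylpent-3-en-1-ol
Conditions: NaBO3·4H2O, THF/H2O (1:1), rt, 3 h
Reagents that add atoms: NaBO3·4H2O (sodium perborate, supplies the hydroxyl oxygen), [Na+].[O-]OB=O
Why: Oxidation of a secondary boronic ester: the peroxide adds to boron and carbon migrates from boron to oxygen with retention, so the S configuration of 7 is carried into 8. The mild, nearly neutral reagent should spare the furan and the alkene.

Step 4
Reactants: 8 (S)-1-(furan-3-yl)-4-methylpent-3-en-1-ol; 9 3-methylbut-2-enoic acid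
Product: 10 (S)-1-(furan-3-yl)-4-methylpent-3-en-1-yl 3-methylbut-2-enoate
Conditions: DCC, DMAP (cat.), CH2Cl2, 0 °C to rt
Reagents that add atoms: none
Why: Steglich esterification through the O-acylisourea and the acylpyridinium of 9; the carbinol C–O bond is not broken, so the configuration is retained. The absence of a strong base and the low temperature should keep the acyl double bond in conjugation.

Step 5
Reactants: 10 (S)-1-(furan-3-yl)-4-methylpent-3-en-1-yl 3-methylbut-2-enoate; 11 2-bromo-1,4-dimethoxybenzene
Product: 13 (S)-1-[5-(2,5-dimethoxyphenyl)furan-3-yl]-4-methylpent-3-en-1-yl 3-methylbut-2-enoate, via furyl boronic ester 12 (not isolated)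
Conditions: [Ir(OMe)(cod)]2 (cat.), dtbpy (cat.), B2pin2 (1 equiv), THF, rt to 50 °C; evaporate; then 11, Pd(OAc)2 (cat.), SPhos, K3PO4, THF/H2O, 50 °C
Reagents that add atoms: none
Why: Iridium-catalysed C–H borylation of furans with B2pin2 takes place at the α-positions under steric control, so the C5–H remote from the branched side chain should be borylated in preference to the flanked C2–H, giving 12. Suzuki–Miyaura coupling with 11 in the same flask, with an electron-rich biaryl phosphine for the hindered, electron-rich bromide, then forms the furan–arene bond before the labile 2-furylboronate can lose boron. Neither catalyst touches the ester, the alkene or the stereocentre.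

Step 6
Reactants: 13 (S)-1-[5-(2,5-dimethoxyphenyl)furan-3-yl]-4-methylpent-3-en-1-yl 3-methylbut-2-enoate
Product: 14 (S)-1-[5-(3,6-dioxocyclohexa-1,4-dien-1-yl)furan-3-yl]-4-methylpent-3-en-1-yl 3-methylbut-2-enoate
Conditions: (NH4)2Ce(NO3)6, MeCN/H2O, 0 °C, 15 min
Reagents that add atoms: water (supplies both quinone oxygens), O
Why: Oxidative demethylation of a hydroquinone dimethyl ether by tetravalent cerium: two one-electron oxidations, attack of water at the two methoxy-bearing carbons and loss of methanol give the 1,4-benzoquinone. A short reaction time at 0 °C with a small excess of oxidant should spare the furan, the alkene and the ester, and the stereocentre is remote from the reacting ring.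

## Compound list

1 | 4-methylpent-3-en-1-ol | CC(C)=CCCO | starting material
2 | N,N-diisopropylcarbamoyl chloride | CC(C)N(C(C)C)C(Cl)=O | starting material
3 | 4-methylpent-3-en-1-yl N,N-diisopropylcarbamate | CC(C)=CCCOC(=O)N(C(C)C)C(C)C | intermediate
4 | 2-(furan-3-yl)-4,4,5,5-tetramethyl-1,3,2-dioxaborolane | CC1(C)OB(OC1(C)C)c1ccoc1 | starting material
5 | (R)-1-lithio-4-methylpent-3-en-1-yl N,N-diisopropylcarbamate, as its (+)-sparteine complex (diamine omitted from the SMILES) | CC(C)=CC[C@@H]([Li])OC(=O)N(C(C)C)C(C)C | intermediate (not isolated)
6 | lithium [(R)-1-(N,N-diisopropylcarbamoyloxy)-4-methylpent-3-en-1-yl](furan-3-yl)(pinacolato)borate | CC(C)=CC[C@@H]([B-]1(c2ccoc2)OC(C)(C)C(C)(C)O1)OC(=O)N(C(C)C)C(C)C.[Li+] | intermediate (not isolated)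
7 | (S)-2-[1-(furan-3-yl)-4-methylpent-3-en-1-yl]-4,4,5,5-tetramethyl-1,3,2-dioxaborolane | CC(C)=CC[C@H](B1OC(C)(C)C(C)(C)O1)c1ccoc1 | intermediate
8 | (S)-1-(furan-3-yl)-4-methylpent-3-en-1-ol | CC(C)=CC[C@H](O)c1ccoc1 | intermediate
9 | 3-methylbut-2-enoic acid | CC(C)=CC(=O)O | starting material
10 | (S)-1-(furan-3-yl)-4-methylpent-3-en-1-yl 3-methylbut-2-enoate | CC(C)=CC[C@H](OC(=O)C=C(C)C)c1ccoc1 | intermediate
11 | 2-bromo-1,4-dimethoxybenzene | COc1ccc(OC)c(Br)c1 | starting material
12 | (S)-4-methyl-1-[5-(4,4,5,5-tetramethyl-1,3,2-dioxaborolan-2-yl)furan-3-yl]pent-3-en-1-yl 3-methylbut-2-enoate | CC(C)=CC[C@H](OC(=O)C=C(C)C)c1coc(B2OC(C)(C)C(C)(C)O2)c1 | intermediate (not isolated)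
13 | (S)-1-[5-(2,5-dimethoxyphenyl)furan-3-yl]-4-methylpent-3-en-1-yl 3-methylbut-2-enoate | CC(C)=CC[C@H](OC(=O)C=C(C)C)c1coc(-c2cc(OC)ccc2OC)c1 | intermediate
14 | (S)-1-[5-(3,6-dioxocyclohexa-1,4-dien-1-yl)furan-3-yl]-4-methylpent-3-en-1-yl 3-methylbut-2-enoate | CC(C)=CC[C@H](OC(=O)C=C(C)C)c1coc(C2=CC(=O)C=CC2=O)c1 | target

## Step count and risks

Total: 6 steps. Longest linear sequence: 6 steps (1 to 3 to 7 to 8 to 10 to 13 to 14); 2, 4, 9 and 11 are purchased.

**Step 2 (key step).** The most likely failures are three. The 1,2-shift may be incomplete, because a carbamate is only a moderate leaving group, so the ate complex could persist and lose boron on work-up. The enantiomeric purity may erode if the deprotonation is not fully selective. The allylic position may be deprotonated in competition, followed by β-elimination of the carbamate.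
The fallback sets out from 1 and returns at 8; it gives up the umpolung for an asymmetric ketone reduction.
- 1 would be oxidised with Dess–Martin periodinane to 4-methylpent-3-enal F1, used at once.
- 3-Bromofuran and n-BuLi at −78 °C would give furan-3-yllithium F2. After transmetallation with CeCl3 to suppress enolisation, it would add to F1 to give racemic 1-(furan-3-yl)-4-methylpent-3-en-1-ol F3.
- Buffered Dess–Martin oxidation would give 1-(furan-3-yl)-4-methylpent-3-en-1-one F4.
- Corey–Bakshi–Shibata reduction with (R)-2-methyl-CBS-oxazaborolidine and BH3·SMe2 would give 8. This is the enantiomer of the catalyst expected to give the S alcohol when the furyl ring acts as the larger group.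

**Step 5.** Borylation may occur at the hindered α-position or twice. The 2-furylboronate may lose boron by protonolysis faster than it transmetallates. Oxidative addition into the electron-rich, ortho-substituted bromide may be slow.
The fallback sets out from 3 and returns at 13; it fixes the furan substitution by ring construction, as in Alternative 1.
- A4 would be prepared from A1 and A2 through A3.
- Miyaura borylation (PdCl2(dppf), B2pin2, KOAc, dioxane, 80 °C) would give 2-[5-(2,5-dimethoxyphenyl)furan-3-yl]-4,4,5,5-tetramethyl-1,3,2-dioxaborolane F5.
- F5 would replace 4 in the conditions of step 2 with 3. Through the lithium boronate complex F6 this would give (S)-2-[1-[5-(2,5-dimethoxyphenyl)furan-3-yl]-4-methylpent-3-en-1-yl]-4,4,5,5-tetramethyl-1,3,2-dioxaborolane F7.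
- NaBO3·4H2O would give (S)-1-[5-(2,5-dimethoxyphenyl)furan-3-yl]-4-methylpent-3-en-1-ol F8.
- Steglich esterification with 9 would give 13.

**Step 6.** The oxidant may attack the furan, whose free α-position can take up water from the radical cation and open the ring. The acid released may ionise the furylic ester. Over-oxidation of the product is possible on longer exposure.
The fallback sets out from 10 and returns at 14; it replaces oxidative demethylation by a mild hydroquinone oxidation.
- The coupling partner would be 2-bromo-1,4-bis(tert-butyldimethylsilyloxy)benzene F9, one silylation step from commercial 2-bromobenzene-1,4-diol with TBSCl and imidazole.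
- The one-pot borylation and coupling of step 5 with F9 in place of 11 would give (S)-1-[5-[2,5-bis(tert-butyldimethylsilyloxy)phenyl]furan-3-yl]-4-methylpent-3-en-1-yl 3-methylbut-2-enoate F10.
- TBAF buffered with AcOH in THF at 0 °C would give (S)-1-[5-(2,5-dihydroxyphenyl)furan-3-yl]-4-methylpent-3-en-1-yl 3-methylbut-2-enoate F11, the same compound as A6.
- Ag2O with MgSO4 in Et2O would give 14.

**Step 4.** The acyl double bond may migrate out of conjugation during activation of the acid, through a dienolate or vinylketene. Acyl transfer to the hindered furylic alcohol may be slow enough for the activated acid to rearrange to an unreactive N-acylurea.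
The fallback sets out from 8 and returns at 10; it builds the unsaturated acyl group on the ester.
- 8 would be acylated with 2-(diethoxyphosphoryl)acetic acid and DCC to (S)-1-(furan-3-yl)-4-methylpent-3-en-1-yl 2-(diethoxyphosphoryl)acetate F12.
- A Horner–Wadsworth–Emmons reaction with acetone (NaH, THF) would give 10, with the double bond formed directly in conjugation.

## Further compounds

F1 | step 2 | 4-methylpent-3-enal | CC(C)=CCC=O
F2 | step 2 | furan-3-yllithium | [Li]c1ccoc1
F3 | step 2 | racemic 1-(furan-3-yl)-4-methylpent-3-en-1-ol | CC(C)=CCC(O)c1ccoc1
F4 | step 2 | 1-(furan-3-yl)-4-methylpent-3-en-1-one | CC(C)=CCC(=O)c1ccoc1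
F5 | step 5 | 2-[5-(2,5-dimethoxyphenyl)furan-3-yl]-4,4,5,5-tetramethyl-1,3,2-dioxaborolane | COc1ccc(OC)c(-c2cc(B3OC(C)(C)C(C)(C)O3)co2)c1
F6 | step 5 | lithium [(R)-1-(N,N-diisopropylcarbamoyloxy)-4-methylpent-3-en-1-yl][5-(2,5-dimethoxyphenyl)furan-3-yl](pinacolato)borate | CC(C)=CC[C@@H]([B-]1(c2coc(-c3cc(OC)ccc3OC)c2)OC(C)(C)C(C)(C)O1)OC(=O)N(C(C)C)C(C)C.[Li+]
F7 | step 5 | (S)-2-[1-[5-(2,5-dimethoxyphenyl)furan-3-yl]-4-methylpent-3-en-1-yl]-4,4,5,5-tetramethyl-1,3,2-dioxaborolane | CC(C)=CC[C@H](B1OC(C)(C)C(C)(C)O1)c1coc(-c2cc(OC)ccc2OC)c1
F8 | step 5 | (S)-1-[5-(2,5-dimethoxyphenyl)furan-3-yl]-4-methylpent-3-en-1-ol | CC(C)=CC[C@H](O)c1coc(-c2cc(OC)ccc2OC)c1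
F9 | step 6 | 2-bromo-1,4-bis(tert-butyldimethylsilyloxy)benzene | CC(C)(C)[Si](C)(C)Oc1ccc(O[Si](C)(C)C(C)(C)C)c(Br)c1
F10 | step 6 | (S)-1-[5-[2,5-bis(tert-butyldimethylsilyloxy)phenyl]furan-3-yl]-4-methylpent-3-en-1-yl 3-methylbut-2-enoate | CC(C)=CC[C@H](OC(=O)C=C(C)C)c1coc(-c2cc(O[Si](C)(C)C(C)(C)C)ccc2O[Si](C)(C)C(C)(C)C)c1
F11 | step 6 | (S)-1-[5-(2,5-dihydroxyphenyl)furan-3-yl]-4-methylpent-3-en-1-yl 3-methylbut-2-enoate | CC(C)=CC[C@H](OC(=O)C=C(C)C)c1coc(-c2cc(O)ccc2O)c1
F12 | step 4 | (S)-1-(furan-3-yl)-4-methylpent-3-en-1-yl 2-(diethoxyphosphoryl)acetate | CC(C)=CC[C@H](OC(=O)CP(=O)(OCC)OCC)c1ccoc1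
A1 | alternative 1 | 2,5-dimethoxybenzoyl chloride | COc1ccc(OC)c(C(Cl)=O)c1
A2 | alternative 1 | 2-(prop-2-yn-1-yloxy)oxane | C#CCOC1CCCCO1
A3 | alternative 1 | 1-(2,5-dimethoxyphenyl)-4-(oxan-2-yloxy)but-2-yn-1-one | COc1ccc(OC)c(C(=O)C#CCOC2CCCCO2)c1
A4 | alternative 1 | 2-(2,5-dimethoxyphenyl)-4-iodofuran | COc1ccc(OC)c(-c2cc(I)co2)c1
A5 | alternative 2 | (S)-1-[5-(4-ethenyl-4-hydroxy-3-oxocyclobut-1-en-1-yl)furan-3-yl]-4-methylpent-3-en-1-yl 3-methylbut-2-enoate (either configuration at the ring carbinol carbon) | CC(C)=CC[C@H](OC(=O)C=C(C)C)c1coc(C2=CC(=O)C2(O)C=C)c1
A6 | alternative 2 | (S)-1-[5-(2,5-dihydroxyphenyl)furan-3-yl]-4-methylpent-3-en-1-yl 3-methylbut-2-enoate | CC(C)=CC[C@H](OC(=O)C=C(C)C)c1coc(-c2cc(O)ccc2O)c1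
A7 | alternative 3 | 2-[(1S,2S)-2-[5-(2,5-dimethoxyphenyl)furan-3-yl]cyclopropyl]propan-2-ol | CC(C)(O)[C@H]1C[C@@H]1c1coc(-c2cc(OC)ccc2OC)c1
A8 | alternative 3 | (S)-1-[5-(2,5-dimethoxyphenyl)furan-3-yl]-4-methylpent-3-en-1-yl 3-methylbut-2-enoate | CC(C)=CC[C@H](OC(=O)C=C(C)C)c1coc(-c2cc(OC)ccc2OC)c1
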